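**Retrosynthetic overview**
Numbering (tetralin): C1 = CH(aryl), C2 and C3 = CHMe, C4 = CH2, C4a/C8a = ring-fusion carbons, OMe at C6 and C7.
Enabling feature: with C4–C4a cut, C1 bears two identical 3,4-dimethoxyphenyl rings, so it is a prochiral benzhydryl carbon with no stereocentre to prepare. C4a is the ring carbon para to the C7 methoxy group, the innate Friedel–Crafts site of a veratryl ring.
Key disconnection: C2–C3 by a sulfonium [3,3]-sigmatropic shift, and C4–C4a by Friedel–Crafts capture of the thionium ion that the shift releases. The C2 methyl is carried at acyl level and C4 at thionium level, so the precursors are the achiral ynamide 7 and the (Z)-propenyl sulfoxide 11, whose sulfur is the only stereocentre brought in.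
Ring order: both arenes are bought. The ring C1–C2–C3–C4–C4a–C8a is the only ring formed (step 6). The oxazolidinone is a temporary ring that leaves in step 7.
End game: acyl to CH2OH to CH2SPh, then one Raney nickel hydrogenolysis erases both C–S bonds.

Key step: step 6

Assumption: 11 is defined as the enantiomer that gives the drawn 15, and sulfur-to-carbon chirality transfer in step 6 is taken to pass through a chair-like six-membered transition state with the p-tolyl group pseudo-equatorial; the C4 sulfide centre of 15–17 is drawn 3,4-trans, and its configuration has no consequence because C4 becomes CH2 in step 9.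

Step 1
Reactants: 1 3,4-dimethoxybenzaldehyde; 2 ethynylmagnesium bromide
Product: 3 rac-1-(3,4-dimethoxyphenyl)prop-2-yn-1-ol
Conditions: THF, 0 °C to rt; aq NH4Cl
Reagents that add atoms: none
Why: 1,2-addition of an alkynyl Grignard reagent to an aromatic aldehyde; the carbinol centre is racemic and is erased in step 2.

Step 2
Reactants: 3 rac-1-(3,4-dimethoxyphenyl)prop-2-yn-1-ol; 4 1,2-dimethoxybenzene
Product: 5 3,3-bis(3,4-dimethoxyphenyl)prop-1-yne
Conditions: FeCl3 (5 mol %), 4 (3 equiv), MeCN, rt
Reagents that add atoms: none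
Why: Lewis acid-catalysed propargylic Friedel–Crafts substitution (SN1), in which the veratryl-stabilised propargylic cation is attacked by 4 para to a methoxy group, so that the two aryl groups become identical and the new carbon is not stereogenic.

Step 3
Reactants: 5 3,3-bis(3,4-dimethoxyphenyl)prop-1-yne; 6 1,3-oxazolidin-2-one
Product: 7 3-[3,3-bis(3,4-dimethoxyphenyl)prop-1-yn-1-yl]-1,3-oxazolidin-2-one
Conditions: CuCl2 (20 mol %), pyridine, Na2CO3, O2 (1 atm), 6 (5 equiv), toluene, 70 °C, slow addition of 5
Reagents that add atoms: none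
Why: copper-catalysed aerobic oxidative C–N coupling of a terminal alkyne with a cyclic carbamate (ynamide synthesis), with excess 6 and slow addition of 5 holding back Glaser coupling.

Step 4
Reactants: 8 menthyl 4-methylbenzenesulfinate; 9 prop-1-yn-1-ylmagnesium bromide
Product: 10 1-methyl-4-(prop-1-yn-1-ylsulfinyl)benzene
Conditions: toluene/THF, −20 °C; aq NH4Cl
Reagents that add atoms: none
Why: Andersen sulfoxide synthesis, in which the Grignard reagent displaces menthoxide at sulfur with inversion, so the sulfur stereocentre comes from the crystalline commercial sulfinate.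

Step 5
Reactants: 10 1-methyl-4-(prop-1-yn-1-ylsulfinyl)benzene
Product: 11 1-methyl-4-[(Z)-prop-1-en-1-ylsulfinyl]benzene
Conditions: H2 (1 atm), RhCl(PPh3)3 (5 mol %), toluene, rt
Reagents that add atoms: none
Why: homogeneous syn-hydrogenation of a 1-alkynyl sulfoxide with Wilkinson's catalyst should stop at the (Z)-alkenyl sulfoxide and leave sulfur untouched.

Step 6
Reactants: 7 3-[3,3-bis(3,4-dimethoxyphenyl)prop-1-yn-1-yl]-1,3-oxazolidin-2-one; 11 1-methyl-4-[(Z)-prop-1-en-1-ylsulfinyl]benzene (the enantiomer that delivers the 2R,3S thionium ion 14)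
Product: 15 3-{[(1S,2R,3S,4R)-1-(3,4-dimethoxyphenyl)-6,7-dimethoxy-3-methyl-4-(4-methylphenylsulfanyl)-1,2,3,4-tetrahydronaphthalen-2-yl]carbonyl}-1,3-oxazolidin-2-one, via keteniminium ion 12 (not isolated), via vinyloxysulfonium ion 13 (not isolated), via thionium ion 14 (not isolated)
Conditions: HNTf2 (20 mol %), 11 (1.5 equiv), anhydrous CH2Cl2, −40 °C to rt, slow addition of 7
Reagents that add atoms: none
Why: Proposed new method: the acid protonates the ynamide at C2 to give keteniminium 12, the sulfoxide oxygen adds on the side of the C2–H to give the (E)-N,O-ketene acetal 13, a charge-accelerated [3,3]-sigmatropic shift breaks S–O and forms C2–C3, and the released thionium 14 is attacked by the carbon para to a methoxy group of one veratryl ring to form C4–C4a, loss of the arenium proton returning the acid. The closest known reactions are the Brønsted acid-promoted sulfonium [3,3] rearrangement of ynamides with chiral vinyl sulfoxides (ended there by water, giving 1,4-dicarbonyl compounds) and the Pummerer-type thionium Friedel–Crafts cyclisation of veratryl substrates, so the only new element is that a tethered arene instead of water ends the cascade. The single ring closes in 6-exo-trig mode with respect to the C=S+ bond. C2 and C3 are set by the sulfur stereocentre through a chair in which the benzhydryl group (trans to O) is pseudo-equatorial and the (Z)-methyl pseudo-axial, which forces the p-tolyl group pseudo-equatorial and the sulfur lone pair 1,3-diaxial to that methyl and should give the 2,3-trans pair; C1 is set by selection between the two diastereotopic veratryl rings, the spectator ring taking the pseudo-equatorial site trans to the C2 acyl group; C4 is expected 3,4-trans and is erased later. The step needs O-capture of 12 to outrun 5-endo attack by the neighbouring arenes (12 is formed by proton transfer from protonated sulfoxide and so arises next to its trap, helped by excess 11 and slow addition of 7), closure para and not ortho to OMe (secured by the directing methoxy group and by sterics), and exclusion of water so that 14 is not hydrolysed.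

Step 7
Reactants: 15 the tetralin imide from step 6
Product: 16 [(1S,2R,3S,4R)-1-(3,4-dimethoxyphenyl)-6,7-dimethoxy-3-methyl-4-(4-methylphenylsulfanyl)-1,2,3,4-tetrahydronaphthalen-2-yl]methanol
Conditions: LiBH4, H2O (1 equiv), Et2O/THF, 0 °C
Reagents that add atoms: none
Why: reductive cleavage of an N-acyl oxazolidinone with lithium borohydride, which touches no stereocentre and leaves the aryl sulfide and the aryl ethers intact.

Step 8
Reactants: 16 the primary alcohol from step 7
Product: 17 (1S,2R,3S,4R)-1-(3,4-dimethoxyphenyl)-6,7-dimethoxy-3-methyl-4-(4-methylphenylsulfanyl)-2-(phenylsulfanylmethyl)-1,2,3,4-tetrahydronaphthalene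
Conditions: PhSSPh, n-Bu3P, THF, rt to 50 °C
Reagents that add atoms: diphenyl disulfide, c1ccc(cc1)SSc1ccccc1
Why: Hata reaction, in which the alkoxyphosphonium salt of the primary alcohol is displaced by thiolate in an SN2 step at a non-stereogenic carbon.

Step 9
Reactants: 17 the bis-sulfide from step 8
Product: 18 galbulin, (1S,2S,3R)-1-(3,4-dimethoxyphenyl)-6,7-dimethoxy-2,3-dimethyl-1,2,3,4-tetrahydronaphthalene
Conditions: Raney Ni (W-2), EtOH, reflux
Reagents that add atoms: none
Why: Raney nickel desulfurisation (Mozingo-type hydrogenolysis) cleaves both C–S bonds, turning CH2SPh into the C2 methyl and C4–S into CH2, while C1–C3 are untouched (the descriptors at C2 and C3 change only because the sulfur substituents are lost).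

**Compound list**
1 | 3,4-dimethoxybenzaldehyde | COc1ccc(C=O)cc1OC | starting material
2 | ethynylmagnesium bromide | C#C[Mg]Br | starting material
3 | rac-1-(3,4-dimethoxyphenyl)prop-2-yn-1-ol | C#CC(O)c1ccc(OC)c(OC)c1 | intermediate
4 | 1,2-dimethoxybenzene | COc1ccccc1OC | starting material
5 | 3,3-bis(3,4-dimethoxyphenyl)prop-1-yne | C#CC(c1ccc(OC)c(OC)c1)c1ccc(OC)c(OC)c1 | intermediate
6 | 1,3-oxazolidin-2-one | O=C1NCCO1 | starting material
7 | 3-[3,3-bis(3,4-dimethoxyphenyl)prop-1-yn-1-yl]-1,3-oxazolidin-2-one | O=C1OCCN1C#CC(c1ccc(OC)c(OC)c1)c1ccc(OC)c(OC)c1 | intermediate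
8 | menthyl 4-methylbenzenesulfinate (one enantiomer of the crystalline diastereomer; 8, 10, 11 and 13 are drawn without their hand throughout) | CC1CCC(C(C1)OS(=O)c2ccc(C)cc2)C(C)C | starting material
9 | prop-1-yn-1-ylmagnesium bromide | CC#C[Mg]Br | starting material
10 | 1-methyl-4-(prop-1-yn-1-ylsulfinyl)benzene | CC#CS(=O)c1ccc(C)cc1 | intermediate
11 | 1-methyl-4-[(Z)-prop-1-en-1-ylsulfinyl]benzene | C/C=C\S(=O)c1ccc(C)cc1 | intermediate
12 | keteniminium ion (cation of the triflimide salt) | COc1ccc(cc1OC)C(C=C=[N+]1CCOC1=O)c1ccc(OC)c(OC)c1 | intermediate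
13 | (E)-vinyloxysulfonium ion, N,O-ketene acetal (cation) | COc1ccc(cc1OC)C(c1ccc(OC)c(OC)c1)/C=C(/O[S+](c1ccc(C)cc1)/C=C\C)N1CCOC1=O | intermediate
14 | (2R,3S)-thionium ion (cation) | Cc1ccc(cc1)[S+]=C[C@@H](C)[C@@H](C(c1ccc(OC)c(OC)c1)c1ccc(OC)c(OC)c1)C(=O)N1CCOC1=O | intermediate
15 | 3-{[(1S,2R,3S,4R)-1-(3,4-dimethoxyphenyl)-6,7-dimethoxy-3-methyl-4-(4-methylphenylsulfanyl)-1,2,3,4-tetrahydronaphthalen-2-yl]carbonyl}-1,3-oxazolidin-2-one | COc1ccc([C@H]2c3cc(OC)c(OC)cc3[C@H](Sc4ccc(C)cc4)[C@@H](C)[C@@H]2C(=O)N5CCOC5=O)cc1OC | intermediate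
16 | [(1S,2R,3S,4R)-1-(3,4-dimethoxyphenyl)-6,7-dimethoxy-3-methyl-4-(4-methylphenylsulfanyl)-1,2,3,4-tetrahydronaphthalen-2-yl]methanol | COc1ccc([C@H]2c3cc(OC)c(OC)cc3[C@H](Sc4ccc(C)cc4)[C@@H](C)[C@@H]2CO)cc1OC | intermediate
17 | (1S,2R,3S,4R)-1-(3,4-dimethoxyphenyl)-6,7-dimethoxy-3-methyl-4-(4-methylphenylsulfanyl)-2-(phenylsulfanylmethyl)-1,2,3,4-tetrahydronaphthalene | COc1ccc([C@H]2c3cc(OC)c(OC)cc3[C@H](Sc4ccc(C)cc4)[C@@H](C)[C@@H]2CSc5ccccc5)cc1OC | intermediate
18 | galbulin, (1S,2S,3R) | COc1ccc([C@H]2c3cc(OC)c(OC)cc3C[C@@H](C)[C@@H]2C)cc1OC | target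

Total step count: 9. Longest linear sequence: 7 (steps 1, 2, 3, 6, 7, 8, 9).

**Steps most likely to fail**

1. Step 6. The thionium ion may be diverted before the ring closes. Possible diversions are proton loss towards a vinyl sulfide with erosion at C3, capture by the imide oxygen, and capture by traces of water. The choice between the two veratryl rings may also be less clean than the chair model suggests. Fallback: the two bonds are made in separate, known operations.
   - It sets out from 7 and 11. The rearrangement is run in its known hydrolytic form (HNTf2, CH2Cl2, then water) to give the aldehyde 3-[(2R,3S)-2-[bis(3,4-dimethoxyphenyl)methyl]-3-methyl-4-oxobutanoyl]-1,3-oxazolidin-2-one F1.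
   - F1 is converted with 4-methylbenzenethiol and BF3·OEt2 into the dithioacetal 3-[(2R,3S)-2-[bis(3,4-dimethoxyphenyl)methyl]-3-methyl-4,4-bis(4-methylphenylsulfanyl)butanoyl]-1,3-oxazolidin-2-one F2.
   - F2 is ionised with SnCl4 in CH2Cl2 at low temperature for a separate thionium Friedel–Crafts closure, which comes back to the route at 15.

2. Step 3. Base and heat may promote propargyl-to-allene isomerisation at the doubly benzylic carbon, and oxidative homocoupling of the alkyne may compete. Fallback: it sets out from 5, which is first converted (CuI, aq NH3/EtOH, rt) into the isolable alkynylcopper compound [3,3-bis(3,4-dimethoxyphenyl)prop-1-yn-1-yl]copper F3. F3 is then coupled with 6 at room temperature (TMEDA, O2, MeCN) without added inorganic base, and the route is rejoined at 7.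

3. Step 7. Hydride may attack the ring carbonyl of the unsubstituted oxazolidinone (endocyclic cleavage), because the acyl carbon sits between two branched ring carbons. Fallback: it sets out from 15, which is opened with lithium ethanethiolate (EtSH, n-BuLi, THF, 0 °C), a nucleophile that cleaves hindered imides at the exocyclic acyl group. This gives the thioester S-ethyl (1S,2R,3S,4R)-1-(3,4-dimethoxyphenyl)-6,7-dimethoxy-3-methyl-4-(4-methylphenylsulfanyl)-1,2,3,4-tetrahydronaphthalene-2-carbothioate F4. LiAlH4 in THF at 0 °C then reduces F4, and the route is rejoined at 16.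

**Further compounds**
F1 | step 6 | 3-[(2R,3S)-2-[bis(3,4-dimethoxyphenyl)methyl]-3-methyl-4-oxobutanoyl]-1,3-oxazolidin-2-one | O=C[C@@H](C)[C@@H](C(c1ccc(OC)c(OC)c1)c1ccc(OC)c(OC)c1)C(=O)N1CCOC1=O
F2 | step 6 | 3-[(2R,3S)-2-[bis(3,4-dimethoxyphenyl)methyl]-3-methyl-4,4-bis(4-methylphenylsulfanyl)butanoyl]-1,3-oxazolidin-2-one | Cc1ccc(cc1)SC(Sc1ccc(C)cc1)[C@@H](C)[C@@H](C(c1ccc(OC)c(OC)c1)c1ccc(OC)c(OC)c1)C(=O)N1CCOC1=O
F3 | step 3 | [3,3-bis(3,4-dimethoxyphenyl)prop-1-yn-1-yl]copper | [Cu]C#CC(c1ccc(OC)c(OC)c1)c1ccc(OC)c(OC)c1
F4 | step 7 | S-ethyl (1S,2R,3S,4R)-1-(3,4-dimethoxyphenyl)-6,7-dimethoxy-3-methyl-4-(4-methylphenylsulfanyl)-1,2,3,4-tetrahydronaphthalene-2-carbothioate | COc1ccc([C@H]2c3cc(OC)c(OC)cc3[C@H](Sc4ccc(C)cc4)[C@@H](C)[C@@H]2C(=O)SCC)cc1OC
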